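**Plan**

- Retrosynthesis: the two MOM ethers at O7 and O3' are cut first. Ring D (O4'–C2''(Me)2–C3''=C4''–C5') is then opened at C5'–C4'', which leads back to the 4'-O-(2-methylbut-3-yn-2-yl) ether of 7,3'-di-O-MOM-luteolin. Cutting the O4'–C2'' ether bond and the acetal C–O bonds gives luteolin.
- Enabling feature: ring D shares the C4'–C5' edge of ring B and its oxygen is O4'. C3', the other carbon ortho to O4', already carries oxygen, so a [3,3] shift from O4' can rearomatize only after bonding to C5'.
- Forward: rings A, B and C are bought as luteolin. A diphenylmethylene ketal on the catechol lets O7 be capped alone; hydrogenolysis frees the catechol; O4' is propargylated and O3' capped. Ring D is closed last by a thermal Claisen/hydrogen-shift/oxa-6π cascade, and both MOM groups are then removed.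
- Stereochemistry: the target has no stereocentre. The cis C3''=C4'' bond is fixed by ring D, and the only sp3 centre made on the way (C5' of the dienone) is erased on enolization.

Key step: step 6

Assumption: in 7-O-MOM-luteolin the 4'-OH, para to C2 of the chromone, is the phenol that K2CO3 ionizes and alkylates first, and the hydrogen-bonded 5-OH stays untouched under carbonate conditions.

**Step 1**
Reactants: 1 luteolin; 2 dichlorodiphenylmethane
Product: 3 3',4'-O-(diphenylmethylene)luteolin
Conditions: Ph2CCl2 (1.5 equiv), Ph2O, 175 °C
Reagents that add atoms: dichlorodiphenylmethane, ClC(Cl)(c1ccccc1)c1ccccc1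
Why: Ketalization of a catechol with a gem-dichloride: only the 3',4'-diol of ring B can span the Ph2C unit as a five-membered 1,3-benzodioxole, the meta-related 5- and 7-OH of ring A cannot, and HCl leaves the hot mixture as gas.

**Step 2**
Reactants: 3 3',4'-O-(diphenylmethylene)luteolin; 4 chloromethyl methyl ether
Product: 5 7-O-MOM-3',4'-O-(diphenylmethylene)luteolin
Conditions: MOMCl (1.2 equiv), K2CO3 (1.5 equiv), acetone, 0 °C to rt
Reagents that add atoms: chloromethyl methyl ether, COCCl
Why: Williamson-type O-alkylation with an α-chloro ether: with the catechol tied up, the vinylogous-acid 7-OH is the only phenol that carbonate ionizes, while the 5-OH stays locked in its hydrogen bond to the C4 carbonyl.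

**Step 3**
Reactants: 5 7-O-MOM-3',4'-O-(diphenylmethylene)luteolin
Product: 6 7-O-MOM-luteolin
Conditions: H2 (1 atm), Pd/C (10 wt%), THF/MeOH, rt
Reagents that add atoms: none
Why: Catalytic hydrogenolysis of the two doubly benzylic C–O bonds of the diphenylmethylene ketal should release the catechol and diphenylmethane, while the aryl MOM ether and the cross-conjugated C2=C3 bond of the chromone are left alone at 1 atm.

**Step 4**
Reactants: 6 7-O-MOM-luteolin; 7 3-chloro-3-methylbut-1-yne
Product: 8 7-O-MOM-4'-O-(2-methylbut-3-yn-2-yl)luteolin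
Conditions: 3-chloro-3-methylbut-1-yne (1.5 equiv), K2CO3 (1.1 equiv), KI (cat.), CuI (cat.), DMF, 60 °C, Ar
Reagents that add atoms: 3-chloro-3-methylbut-1-yne, C#CC(C)(C)Cl
Why: Copper-assisted O-propargylation of a phenoxide by a tertiary propargylic chloride (substitution through a copper acetylide-derived electrophile): the 4'-OH is para to C2 and so the most acidic free phenol, and one equivalent of carbonate should direct the 2-methylbut-3-yn-2-yl group to O4' and leave the 3'-OH and the chelated 5-OH.

**Step 5**
Reactants: 8 7-O-MOM-4'-O-(2-methylbut-3-yn-2-yl)luteolin; 4 chloromethyl methyl ether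
Product: 9 7,3'-di-O-MOM-4'-O-(2-methylbut-3-yn-2-yl)luteolin
Conditions: MOMCl (1.3 equiv), K2CO3 (2 equiv), acetone, rt
Reagents that add atoms: chloromethyl methyl ether, COCCl
Why: Williamson-type MOM protection: the 3'-OH is the only non-chelated phenol left, and masking it should keep the catechol monoether from oxidation and from adding to the alkyne during the thermolysis.

**Step 6**
Reactants: 9 7,3'-di-O-MOM-4'-O-(2-methylbut-3-yn-2-yl)luteolin
Product: 13 7,3'-di-O-MOM-yinyanghuo E, via allenyl cyclohexadienone 10 (not isolated), via allenyl phenol 11 (not isolated), via ortho-quinone methide 12 (not isolated)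
Conditions: PhNEt2, 180 °C, Ar
Reagents that add atoms: none
Why: Heat drives an aromatic propargyl Claisen ([3,3]-sigmatropic) rearrangement in which the alkyne terminus C4'' bonds to C5' as the O4'–C2'' bond breaks, and the resulting dienone 10 enolizes to the allenyl phenol 11. A 1,5-hydrogen shift from the 4'-OH to the central allene carbon C3'' through a six-membered transition state then gives the Z-configured ortho-quinone methide 12, and a thermally allowed disrotatory oxa-6π electrocyclization rebuilds the O4'–C2'' bond and closes ring D as a six-membered 2H-pyran. The closest known reaction type is the thermal conversion of aryl 1,1-dimethylpropargyl ethers into 2,2-dimethyl-2H-chromenes, where the gem-dimethyl group lowers the barrier of the sigmatropic step. No stereocentre remains, since the sp3 carbon C5' of 10 is flattened on enolization and C2'' carries two methyl groups. The selectivity needed is C5' over C3' as the ortho terminus, and the substrate secures it because a shift to C3' would give a dienone with the OMOM group on its sp3 carbon that cannot enolize and should only revert to 9. The chromone, the chelated 5-OH and both MOM ethers should survive because the basic amine solvent keeps acid away while assisting the proton transfers.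

**Step 7**
Reactants: 13 7,3'-di-O-MOM-yinyanghuo E
Product: 14 Yinyanghuo E
Conditions: HCl (3 M aq.), MeOH/THF, 45 °C
Reagents that add atoms: none
Why: Acid-catalysed transacetalization of the two aryl MOM ethers with methanol (acetal cleavage through the methoxymethyl oxocarbenium ion) should give the free phenols and volatile dimethoxymethane under conditions mild enough for a 2,2-dimethyl-2H-chromene, whose protonation is far slower than acetal ionization.

**Compound list**

1 | luteolin (2-(3,4-dihydroxyphenyl)-5,7-dihydroxy-4H-chromen-4-one) | O=c1cc(-c2ccc(O)c(O)c2)oc2cc(O)cc(O)c12 | starting material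
2 | dichlorodiphenylmethane | ClC(Cl)(c1ccccc1)c1ccccc1 | starting material
3 | 3',4'-O-(diphenylmethylene)luteolin (2-(2,2-diphenyl-1,3-benzodioxol-5-yl)-5,7-dihydroxy-4H-chromen-4-one) | O=c1cc(-c2ccc3c(c2)OC(c2ccccc2)(c2ccccc2)O3)oc2cc(O)cc(O)c12 | intermediate
4 | chloromethyl methyl ether (MOMCl) | COCCl | starting material
5 | 7-O-MOM-3',4'-O-(diphenylmethylene)luteolin | O=c1cc(-c2ccc3c(c2)OC(c2ccccc2)(c2ccccc2)O3)oc2cc(OCOC)cc(O)c12 | intermediate
6 | 7-O-MOM-luteolin (2-(3,4-dihydroxyphenyl)-5-hydroxy-7-(methoxymethoxy)-4H-chromen-4-one) | O=c1cc(-c2ccc(O)c(O)c2)oc2cc(OCOC)cc(O)c12 | intermediate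
7 | 3-chloro-3-methylbut-1-yne | C#CC(C)(C)Cl | starting material
8 | 7-O-MOM-4'-O-(2-methylbut-3-yn-2-yl)luteolin (3'-OH and 5-OH free) | C#CC(C)(C)Oc1ccc(-c2cc(=O)c3c(O)cc(OCOC)cc3o2)cc1O | intermediate
9 | 7,3'-di-O-MOM-4'-O-(2-methylbut-3-yn-2-yl)luteolin (5-OH free) | C#CC(C)(C)Oc1ccc(-c2cc(=O)c3c(O)cc(OCOC)cc3o2)cc1OCOC | intermediate
10 | allenyl cyclohexadienone: ring B as a 2,4-dienone with C4'=O and a 3-methylbuta-1,2-dienyl group on sp3 C5' (racemic, transient) | CC(C)=C=CC1C=C(-c2cc(=O)c3c(O)cc(OCOC)cc3o2)C=C(OCOC)C1=O | intermediate
11 | allenyl phenol: 5'-(3-methylbuta-1,2-dienyl)-7,3'-di-O-MOM-luteolin | CC(C)=C=Cc1cc(-c2cc(=O)c3c(O)cc(OCOC)cc3o2)cc(OCOC)c1O | intermediate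
12 | ortho-quinone methide: C4'=O with a (Z)-3-methylbut-2-enylidene group on C5' | CC(C)=C/C=C1/C=C(-c2cc(=O)c3c(O)cc(OCOC)cc3o2)C=C(OCOC)C1=O | intermediate
13 | 7,3'-di-O-MOM-yinyanghuo E (5-hydroxy-7-(methoxymethoxy)-2-[8-(methoxymethoxy)-2,2-dimethyl-2H-chromen-6-yl]-4H-chromen-4-one) | CC1(C)C=Cc2cc(-c3cc(=O)c4c(O)cc(OCOC)cc4o3)cc(OCOC)c2O1 | intermediate
14 | Yinyanghuo E (5,7-dihydroxy-2-(8-hydroxy-2,2-dimethyl-2H-chromen-6-yl)-4H-chromen-4-one) | CC1(C)C=Cc2cc(-c3cc(=O)c4c(O)cc(O)cc4o3)cc(O)c2O1 | target

**Count**

Total steps: 7. Longest linear sequence: 7 steps, from luteolin 1.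

**Steps most likely to fail**

Step 4. The tertiary chloride is sluggish and prone to elimination, so the excess reagent and base needed to drive it may cause alkylation at the wrong catechol oxygen or at both. The 3'-phenoxide next to the new alkyne may also add to it under the basic copper conditions. The fallback moves the regiochemical decision to a clean substitution with a primary halide and propargylates only after O3' is capped. It sets out from 6. Benzylation with BnCl, NaHCO3 and NaI in DMF at 40 °C, where only the 4'-phenol is ionized, should give 4'-O-benzyl-7-O-MOM-luteolin F1. MOMCl and K2CO3 in acetone should then give 4'-O-benzyl-7,3'-di-O-MOM-luteolin F2. Hydrogenolysis (H2, Pd/C, THF/MeOH) should release 7,3'-di-O-MOM-luteolin F3, in which the 4'-OH is the only reactive phenol. F3 can be pushed to completion with excess 7 (K2CO3, KI, CuI, DMF, 60 °C), and the fallback rejoins the route at 9.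

Step 6. The thermolysis may lose the tertiary propargyl group by ether cleavage back to the phenol, or the allenyl phenol may be diverted to five-membered-ring products before the hydrogen shift. The fallback forms the same C5'–C4'' bond and the same ring D in stages at lower temperature. It sets out from 9. Semi-hydrogenation (H2, Pd/CaCO3 poisoned with Pb(OAc)2, quinoline, EtOAc, rt) should give 7,3'-di-O-MOM-4'-O-(2-methylbut-3-en-2-yl)luteolin F4. Its aromatic Claisen rearrangement in xylene at about 120 °C should deliver the prenyl group to C5' for the same reason as in step 6, giving 5'-prenyl-7,3'-di-O-MOM-luteolin F5. Dehydrogenative cyclization with DDQ in refluxing 1,4-dioxane, which passes through the ortho-quinone methide 12, should close ring D, and the fallback rejoins the route at 13.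

Step 7. The acid may add methanol or water across the C3''=C4'' bond of ring D, and a slow second MOM cleavage would prolong that exposure. The fallback removes the acetals before ring D exists. It sets out from 9. HCl in MeOH/THF should cleave both MOM ethers while the tertiary propargyl ether, which ionizes far less readily than the acetal, stays in place, giving 4'-O-(2-methylbut-3-yn-2-yl)luteolin F6. Heating F6 in PhNEt2 at 180 °C should run the same Claisen/hydrogen-shift/oxa-6π cascade on the free phenol, and the fallback arrives directly at 14.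

**Further compounds**

F1 | step 4 | 4'-O-benzyl-7-O-MOM-luteolin | O=c1cc(-c2ccc(OCc3ccccc3)c(O)c2)oc2cc(OCOC)cc(O)c12
F2 | step 4 | 4'-O-benzyl-7,3'-di-O-MOM-luteolin | O=c1cc(-c2ccc(OCc3ccccc3)c(OCOC)c2)oc2cc(OCOC)cc(O)c12
F3 | step 4 | 7,3'-di-O-MOM-luteolin | O=c1cc(-c2ccc(O)c(OCOC)c2)oc2cc(OCOC)cc(O)c12
F4 | step 6 | 7,3'-di-O-MOM-4'-O-(2-methylbut-3-en-2-yl)luteolin | C=CC(C)(C)Oc1ccc(-c2cc(=O)c3c(O)cc(OCOC)cc3o2)cc1OCOC
F5 | step 6 | 5'-prenyl-7,3'-di-O-MOM-luteolin | CC(C)=CCc1cc(-c2cc(=O)c3c(O)cc(OCOC)cc3o2)cc(OCOC)c1O
F6 | step 7 | 4'-O-(2-methylbut-3-yn-2-yl)luteolin | C#CC(C)(C)Oc1ccc(-c2cc(=O)c3c(O)cc(O)cc3o2)cc1O
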